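- The vessel is closed, stirred and held at one temperature, so you can compare runs by charge, asking what share of each charge has become target (the yield) at the last reading.

| flask | starting material | target | time |
|---|---|---|---|
| Sunday's | 100 mM |  |  |
| Saturday's | 50.0 mM |  |  |
| Wednesday's | 100 mM | 50.0 mM |  |
| Friday's | 150 mM |  |  |
| Tuesday's | 400 mM |  | 3.9 h |

| run | time / h | [target] / mM |
|---|---|---|
| Sunday's run | 0.16 | 1.5 |
| Sunday's run | 0.25 | 4.9 |
| Sunday's run | 0.39 | 8.9 |
| Sunday's run | 0.62 | 13.7 |
| Sunday's run | 0.98 | 24.4 |
| Sunday's run | 1.6 | 35.8 |
| Sunday's run | 2.5 | 41.3 |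
| Sunday's run | 3.9 | 48.4 |
| Saturday's run | 0.16 | 0.7 |
| Saturday's run | 0.25 | 1.0 |
| Saturday's run | 0.39 | 2.3 |
| Saturday's run | 0.62 | 7.2 |
| Saturday's run | 0.98 | 13.5 |
| Saturday's run | 1.6 | 18.6 |
| Saturday's run | 2.5 | 24.2 |
| Saturday's run | 3.9 | 24.9 |
| Wednesday's run | 0.16 | 51.7 |
| Wednesday's run | 0.25 | 54.7 |
| Wednesday's run | 0.39 | 56.4 |
| Wednesday's run | 0.62 | 65.0 |
| Wednesday's run | 0.98 | 74.8 |
| Wednesday's run | 1.6 | 84.1 |
| Wednesday's run | 2.5 | 91.3 |
| Wednesday's run | 3.9 | 97.3 |
| Friday's run | 0.16 | 3.4 |
| Friday's run | 0.25 | 6.4 |
| Friday's run | 0.39 | 11.9 |
| Friday's run | 0.62 | 22.2 |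
| Friday's run | 0.98 | 34.0 |
| Friday's run | 1.6 | 50.0 |
| Friday's run | 2.5 | 58.8 |
| Friday's run | 3.9 | 65.6 |

(standard deviation of a reading: 0.8 mM)

- Overall: starting material -> target.
- Constant volume, constant temperature.
- An order is taken over about fifteen percent of the charge, up and down.

* reaction order in [starting material] at the outset, round the charge of the Sunday's run, defined at two percent of the starting material turned into target (one fixed amount of target, the same in the runs compared)
* target in the Tuesday's run at 3.9 h, as a share of the starting material charged

- That share is 49.8% in Saturday's run and 43.7% in Friday's, so it falls as the charge rises, and my first upper bound for Tuesday's run is Friday's share.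
- The amount of target made has risen with the charge so far, so Friday's amount over Tuesday's charge gives my first lower bound, 16.4%.
- To tighten from below, I continue the fall in a straight line, which gives 28.6% for Tuesday's run; this line reaches a zero share at 871 mM, so I judge it too steep and keep it as my lower bound.
- To tighten from above, I draw the straight line through one over the share instead, which reads a low-charge share of 53.5% and a crossing charge, the charge at which the share at the last reading has fallen to half of that value, of 671 mM.
- Tuesday's charge lies below that crossing, and the curve gives 33.5%, so my bracket runs from 28.6% to 33.5%.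
- The forecast says an order of 0.8 and a share of 31%, the share on the ground that “A saturating extrapolation gives about 120 mM at 400 mM, near 30%.” Its share stands inside my bracket.
- The flask gives 31.4%, also inside the bracket, and an order of 0.61, lower than the forecast's.

    starting material → intermediate (0.6192 h⁻¹)
    intermediate → target (2.779 h⁻¹)
    starting material → decomposed substrate (0.4068 h⁻¹)
    2 starting material → homo dimer (2.808 M⁻¹ h⁻¹)

- In Tuesday's run the path from two starting material to homo dimer holds the share down: the same run without that path gives 58.6% instead of 31.4%. The curve built on the crossing charge put Tuesday's run 2.1 percentage points above the flask. At the charge of Wednesday's run, a run the curve was not drawn through, it gives 46.6%, and the target gained beyond what was added reads 47.3% of the charge at the last reading of Wednesday's run.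

The data stem from a simulated flask on assumed constants; noise was put on by code.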